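The numbers were chosen freely; the result is computed.

This flask cannot come to rest at a balance of substrate and dormant form, because the target takes substrate at 0.0168 min⁻¹ even from the seed, faster than substrate leaks into the dormant form at 0.0025 min⁻¹, and the target's way has no arrow back.

    substrate + target → 2 target (k1 = 240 L mol⁻¹ min⁻¹)
    substrate ⇌ dormant form (K2 = 2.7, k2 = 0.0025 min⁻¹)
    substrate → target (k3 = 0.0012 min⁻¹)

substrate 14 mM (in portions, 4); target 0.0700 mM; time 8.0 d; the portions of substrate follow each other after 40 min, the first at the start

- the state of affairs at 8.0 d: stopped, and by what, or still going (all of the substrate has reacted / forward and back rates have come level / it is still moving)
- how much target there is at 8.0 d, in percent of the substrate charged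

The charge comes in portions, so I ask first whether each is consumed before the next. On the first portion the target doubles in about 0.825 min, much shorter than the 40 min between portions, so I expect each to go quickly. But a little substrate slips into the dormant form, out of the target's reach, and returns by the back arrow, whose constant is 0.0025 min⁻¹ divided by 2.7. Once target stands near the charge, released substrate is caught at 3.36 min⁻¹, far faster than it is released, so control passes to the back arrow, the rate-limiting step of the last conversion. I carry one quantity: the return half-life, the time in which the dormant form halves while released substrate is caught, 0.520 d. The run lasts 15.4 of these, so I reckon that dormant form standing from the start falls to 0.00233 % of itself. Each route turns one substrate into one target, so I expect target at 100.5 % of the charge, seed included.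

The forecast says all of the substrate has reacted, with target at 100.5 %, on the ground that "Equilibrium never holds because the target drains substrate irreversibly".

The flask gives all of the substrate has reacted, with target at 101 %. Its dormant form reads 0.334 % at 0.0833 d, just before the last addition. The neighbour flask, left until 3.0 d, runs 5.61 return half-lives past that addition, so I reckon that reading down to 0.00683 %, leaving out the leak from the last portion. That neighbour flask reads 0.00729 % of dormant form at 3.00 d.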